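(The earlier runs and the new flask are calculated for substances that don't exist, noise included.)

| setting | red | cedar | maple | ash |
|---|---|---|---|---|
| starting complex | 0.050 M | 0.033 M | 0.033 M | 0.033 M |
| incoming ligand | 0.033 M | 0.0330 M | 0.0660 M | 0.132 M |
| leaving ligand | 0.0165 M | 0.0165 M | 0.0165 M | 0.0165 M |
| remark | run made earlier |  |  |  |
| time |  | 15 d | 15 d | 15 d |

red run (percent of the starting complex charged)

| time / d | complex with one exchanged / % | starting complex / % |
|---|---|---|
| 2.50 | 56.5 | 42.5 |
| 5.00 | 61.8 | 37.8 |
| 6.00 | 62.3 | 37.6 |
| 10.0 | 63.6 | 37.3 |

(scatter of a reading: 0.5 percentage points)

1. complex with one exchanged at the end, in percent of the starting complex charged, for each flask in turn (cedar, maple, ash)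

- what is said of complex with one exchanged includes crystals
- crystals is a solid; its amount is given per volume of the solution
- the numbers in the tables scatter with a standard deviation of 0.5 percentage points
- on the list of suspects stand: starting complex + incoming ligand <-> leaving ligand + complex with one exchanged; complex with one exchanged + incoming ligand <-> leaving ligand + complex with two exchanged; crystals <-> complex with one exchanged
- no earlier run changes the charge of incoming ligand; that part of a forecast is a guess

Start with the easy step and add the two columns of the red run at 10.0 d: they give 100.9%, within scatter of the charge, so no second exchange shows there. Then climb the ladder of times. On the lowest rung, the first exchange in the red run reaches 88.8% of its last reading by 2.50 d; on the next, the red readings of complex with one exchanged go from 62.3% at 6.00 d to 63.6% at 10.0 d; on the top rung stands the asked 15 d, which is longer, so treat each end as a balance.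

At the last red reading, take 18.6 mM starting complex, 1.20 mM incoming ligand and 48.3 mM leaving ligand. This gives 0.463 mM, a rough reading since the incoming ligand left is a small difference of large numbers. Carry it as Q, the concentration of starting complex times that of incoming ligand over that of leaving ligand at balance, a reaction quotient that stays constant if crystals keep the dissolved complex with one exchanged saturated.

Reckon cedar by iteration, where the two charges match and so, with the second exchange set aside, equal amounts s of both remain: assuming full conversion gives s = 4.79 mM, and putting that back gives 4.55 mM, hence 86.2% complex with one exchanged. For maple, Q with the first exchange taken as complete leaves 2.11% starting complex, and the second exchange, which no reading measures, takes an unknown further share.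

The forecast gives 86%, 89% and 77%, arguing that “excess ligand drives second exchange”.

The flasks give 83.3%, 92.6% and 86.1%, and the forecast parts furthest in ash, by 9.1 percentage points.

    starting complex + incoming ligand ⇌ leaving ligand + complex with one exchanged (K = 2.10, k = 1.40 L mol⁻¹ h⁻¹)
    complex with one exchanged + incoming ligand ⇌ leaving ligand + complex with two exchanged (K = 2.00, k = 3.30 L mol⁻¹ h⁻¹)
    crystals ⇌ complex with one exchanged, rate k3*(cs3 - [complex with one exchanged]) while solid is left; crystals form when [complex with one exchanged] > cs3 (solubility = 1.20 mM, k = 7.00 h⁻¹)

In cedar the first exchange ran while starting complex and incoming ligand stood together, and by 7.50 d it had left 17.7% of starting complex beside 77.8% crystals, ending at 15.8% with 79.7% crystals, where Q and the two ligands standing in cedar give 12.6%. In maple the second exchange ran beside the first while incoming ligand remained, 49% of its charge at the end, reaching 4.69% complex with two exchanged beside 89.0% crystals, and Q with the two ligands standing in maple gives 2.18% starting complex where maple holds 2.69%.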